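## Retrosynthetic overview

1. The seven-membered ring is closed last, by ring-closing metathesis (C-8=C-9) of a trans-1,2-disubstituted cyclopentane that carries the C-10 vinyl carbinol and the C-6 methallyl carbinol ester.
2. The C-4 isopropyl carbinol comes from isopropylcerium addition to a cyclopentanone, itself obtained by conjugate reduction of a cyclopentenone.
3. Key C-5–C-6 bond: intermolecular anti-selective boron aldol addition of a 4,4-disubstituted cyclopent-2-enone (α′-enolate) to 3-methylbut-3-enal, setting C-5 and C-6.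
4. The five-membered ring is formed first, by intramolecular aldol condensation of a γ-keto aldehyde built from levulinate.
5. C-10 and quaternary C-1 come from an Evans aldol with acrolein followed by Fráter–Seebach methylation.

Assumption: locants C-1 to C-10 are daucane numbers (C-1 quaternary CMe, C-4 isopropyl carbinol, C-5 ring-fusion CH, C-6 ester carbinol, C-8=C-9 ring alkene, C-10 allylic carbinol); TBS = tert-butyldimethylsilyl, TES = triethylsilyl.

## Route

Step 1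
Reactants: 1 ethyl 4-oxopentanoate (ethyl levulinate)
Product: 2 ethyl 3-(2-methyl-1,3-dioxolan-2-yl)propanoate
Conditions: HOCH2CH2OH, p-TsOH·H2O (cat.), toluene, reflux, Dean–Stark
Reagents that add atoms: ethylene glycol OCCO
Why: Acid-catalysed ketalisation with azeotropic removal of water masks the ketone so that only the acyl carbonyl is enolised later.

Step 2
Reactants: 2 ethyl 3-(2-methyl-1,3-dioxolan-2-yl)propanoate
Product: 3 3-(2-methyl-1,3-dioxolan-2-yl)propanoic acid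
Conditions: NaOH, THF/MeOH/H2O, rt; then cold 1 M HCl to pH 4
Reagents that add atoms: sodium hydroxide [Na+].[OH-]
Why: Saponification of the ester, the dioxolane being stable to base and to a brief cold work-up at pH 4.

Step 3
Reactants: 3 3-(2-methyl-1,3-dioxolan-2-yl)propanoic acid; 4 (4S)-4-benzyl-1,3-oxazolidin-2-one
Product: 6 (4S)-4-benzyl-3-[3-(2-methyl-1,3-dioxolan-2-yl)propanoyl]-1,3-oxazolidin-2-one, via mixed pivalic anhydride 5 (not isolated)
Conditions: t-BuCOCl, Et3N, THF, −20 °C; then LiCl, 4, −20 °C → rt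
Reagents that add atoms: none
Why: N-acylation of the Evans auxiliary through the mixed anhydride, which is attacked at its less hindered carbonyl.

Step 4
Reactants: 6 (4S)-4-benzyl-3-[3-(2-methyl-1,3-dioxolan-2-yl)propanoyl]-1,3-oxazolidin-2-one; 7 acrolein
Product: 9 (4S)-4-benzyl-3-[(2S,3R)-3-hydroxy-2-[(2-methyl-1,3-dioxolan-2-yl)methyl]pent-4-enoyl]-1,3-oxazolidin-2-one, via boron Z-enolate 8 (not isolated)
Conditions: Bu2BOTf, iPr2NEt, CH2Cl2, −78 → 0 °C; 7, −78 → 0 °C; then pH 7 buffer, MeOH, 30% H2O2, 0 °C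
Reagents that add atoms: none
Why: Evans syn aldol addition, in which the Z-boron enolate reacts through a Zimmerman–Traxler chair on the face away from the benzyl group and so fixes C-10 as R (the α-centre formed here is erased in step 6).

Step 5
Reactants: 9 (4S)-4-benzyl-3-[(2S,3R)-3-hydroxy-2-[(2-methyl-1,3-dioxolan-2-yl)methyl]pent-4-enoyl]-1,3-oxazolidin-2-one
Product: 10 methyl (2S,3R)-3-hydroxy-2-[(2-methyl-1,3-dioxolan-2-yl)methyl]pent-4-enoate
Conditions: NaOMe (0.2 equiv), MeOH, −10 °C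
Reagents that add atoms: methanol CO
Why: Methoxide-catalysed transesterification releases the recoverable auxiliary, and any α-epimerisation is harmless because that centre is enolised next.

Step 6
Reactants: 10 methyl (2S,3R)-3-hydroxy-2-[(2-methyl-1,3-dioxolan-2-yl)methyl]pent-4-enoate
Product: 12 methyl (2S,3R)-3-hydroxy-2-methyl-2-[(2-methyl-1,3-dioxolan-2-yl)methyl]pent-4-enoate, via dilithium dianion 11 (not isolated)
Conditions: LiN(iPr)2 (2.3 equiv), THF, −78 → −20 °C; MeI, DMPU, −78 → −10 °C; then H2O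
Reagents that add atoms: iodomethane CI
Why: Fráter–Seebach alkylation, in which the lithium-chelated alkoxide-enolate is methylated on the face opposite the vinyl group, giving quaternary C-1 with methyl anti to the C-10 hydroxyl.

Step 7
Reactants: 12 methyl (2S,3R)-3-hydroxy-2-methyl-2-[(2-methyl-1,3-dioxolan-2-yl)methyl]pent-4-enoate
Product: 13 methyl (2S,3R)-3-[(tert-butyldimethylsilyl)oxy]-2-methyl-2-[(2-methyl-1,3-dioxolan-2-yl)methyl]pent-4-enoate
Conditions: TBSOTf, 2,6-lutidine, CH2Cl2, −78 → 0 °C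
Reagents that add atoms: tert-butyldimethylsilyl triflate CC(C)(C)[Si](C)(C)OS(=O)(=O)C(F)(F)F
Why: Silyl triflate silylation protects the hindered neopentyl carbinol without a free alkoxide, so no retro-aldol can occur.

Step 8
Reactants: 13 methyl (2S,3R)-3-[(tert-butyldimethylsilyl)oxy]-2-methyl-2-[(2-methyl-1,3-dioxolan-2-yl)methyl]pent-4-enoate
Product: 14 (2R,3R)-3-[(tert-butyldimethylsilyl)oxy]-2-methyl-2-[(2-methyl-1,3-dioxolan-2-yl)methyl]pent-4-en-1-ol
Conditions: i-Bu2AlH (2.5 equiv), CH2Cl2, −78 → 0 °C; aq. KNaC4H4O6 (potassium sodium tartrate)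
Reagents that add atoms: none
Why: Hydride reduction of the ester to the primary alcohol, the aluminium alkoxide being too weakly basic to trigger silyl migration.

Step 9
Reactants: 14 (2R,3R)-3-[(tert-butyldimethylsilyl)oxy]-2-methyl-2-[(2-methyl-1,3-dioxolan-2-yl)methyl]pent-4-en-1-ol
Product: 15 (2S,3R)-3-[(tert-butyldimethylsilyl)oxy]-2-methyl-2-[(2-methyl-1,3-dioxolan-2-yl)methyl]pent-4-enal
Conditions: Dess–Martin periodinane, NaHCO3 (buffer), CH2Cl2, 0 °C → rt
Reagents that add atoms: none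
Why: Dess–Martin oxidation gives an aldehyde with no α-hydrogen, so it can neither epimerise nor enolise.

Step 10
Reactants: 15 (2S,3R)-3-[(tert-butyldimethylsilyl)oxy]-2-methyl-2-[(2-methyl-1,3-dioxolan-2-yl)methyl]pent-4-enal
Product: 18 (4R)-4-[(1R)-1-[(tert-butyldimethylsilyl)oxy]prop-2-en-1-yl]-4-methylcyclopent-2-en-1-one, via keto aldehyde 16 (not isolated), via aldol 17 (not isolated)
Conditions: PPTS (cat.), acetone/H2O, 55 °C; evaporate; then KOH (0.3 equiv), MeOH, rt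
Reagents that add atoms: water O
Why: Ketal hydrolysis followed by intramolecular aldol condensation, in which the methyl ketone can only attack the non-enolisable aldehyde to close the five-membered ring, with no stereocentre touched.

Step 11
Reactants: 19 3-methylbut-3-en-1-ol
Product: 20 3-methylbut-3-enal
Conditions: Dess–Martin periodinane, NaHCO3 (buffer), CH2Cl2, 0 °C; cold filtered solution used at once
Reagents that add atoms: none
Why: Buffered Dess–Martin oxidation gives the β,γ-unsaturated aldehyde without the base that would conjugate it.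

Step 12
Reactants: 18 (4R)-4-[(1R)-1-[(tert-butyldimethylsilyl)oxy]prop-2-en-1-yl]-4-methylcyclopent-2-en-1-one; 20 3-methylbut-3-enal
Product: 22 (4S,5S)-4-[(1R)-1-[(tert-butyldimethylsilyl)oxy]prop-2-en-1-yl]-5-[(1S)-1-hydroxy-3-methylbut-3-en-1-yl]-4-methylcyclopent-2-en-1-one, via boron dienolate 21 (not isolated)
Conditions: Bu2BOTf, iPr2NEt, CH2Cl2, −78 → 0 °C; 20 (2 equiv), −78 → −30 °C; then pH 7 buffer, MeOH, 30% H2O2, 0 °C
Reagents that add atoms: none
Why: Boron-mediated intermolecular aldol addition in which only the α′ position can enolise, the ring-fixed E-enolate gives the anti adduct through a Zimmerman–Traxler chair (C-6 S), and the aldehyde approaches opposite the bulky silyloxyallyl group (C-5 S, cis to the C-1 methyl).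

Step 13
Reactants: 22 (4S,5S)-4-[(1R)-1-[(tert-butyldimethylsilyl)oxy]prop-2-en-1-yl]-5-[(1S)-1-hydroxy-3-methylbut-3-en-1-yl]-4-methylcyclopent-2-en-1-one
Product: 23 (4S,5S)-4-[(1R)-1-[(tert-butyldimethylsilyl)oxy]prop-2-en-1-yl]-4-methyl-5-[(1S)-3-methyl-1-[(triethylsilyl)oxy]but-3-en-1-yl]cyclopent-2-en-1-one
Conditions: TESOTf, 2,6-lutidine, CH2Cl2, −78 °C
Reagents that add atoms: triethylsilyl triflate CC[Si](CC)(CC)OS(=O)(=O)C(F)(F)F
Why: Low-temperature silylation caps the aldol hydroxyl, preventing retro-aldol and elimination, with a group removable later in the presence of TBS.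

Step 14
Reactants: 23 (4S,5S)-4-[(1R)-1-[(tert-butyldimethylsilyl)oxy]prop-2-en-1-yl]-4-methyl-5-[(1S)-3-methyl-1-[(triethylsilyl)oxy]but-3-en-1-yl]cyclopent-2-en-1-one
Product: 24 (2S,3S)-3-[(1R)-1-[(tert-butyldimethylsilyl)oxy]prop-2-en-1-yl]-3-methyl-2-[(1S)-3-methyl-1-[(triethylsilyl)oxy]but-3-en-1-yl]cyclopentan-1-one
Conditions: [(Ph3P)CuH]6 (0.4 equiv), degassed benzene, H2O (5 equiv), rt
Reagents that add atoms: none
Why: Conjugate reduction with Stryker's copper hydride saturates only the enone C=C, leaving the isolated alkenes alone and forming the enolate away from C-5, so C-5 keeps its configuration.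

Step 15
Reactants: 24 (2S,3S)-3-[(1R)-1-[(tert-butyldimethylsilyl)oxy]prop-2-en-1-yl]-3-methyl-2-[(1S)-3-methyl-1-[(triethylsilyl)oxy]but-3-en-1-yl]cyclopentan-1-one
Product: 25 (1R,2S,3S)-3-[(1R)-1-[(tert-butyldimethylsilyl)oxy]prop-2-en-1-yl]-3-methyl-2-[(1S)-3-methyl-1-[(triethylsilyl)oxy]but-3-en-1-yl]-1-(propan-2-yl)cyclopentan-1-ol
Conditions: CeCl3 (anhydrous, 3 equiv), iPrMgCl (3 equiv), THF, −78 °C, 1 h; then 24, −78 → −40 °C; aq. NH4Cl
Reagents that add atoms: isopropylmagnesium chloride CC(C)[Mg]Cl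
Why: Organocerium 1,2-addition (Imamoto conditions) suppresses enolisation and reduction, and attack trans to the adjacent C-5 side chain gives the 4R carbinol with hydroxyl cis to that chain.

Step 16
Reactants: 25 (1R,2S,3S)-3-[(1R)-1-[(tert-butyldimethylsilyl)oxy]prop-2-en-1-yl]-3-methyl-2-[(1S)-3-methyl-1-[(triethylsilyl)oxy]but-3-en-1-yl]-1-(propan-2-yl)cyclopentan-1-ol
Product: 26 (1R,2S,3S)-3-[(1R)-1-[(tert-butyldimethylsilyl)oxy]prop-2-en-1-yl]-2-[(1S)-1-hydroxy-3-methylbut-3-en-1-yl]-3-methyl-1-(propan-2-yl)cyclopentan-1-ol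
Conditions: PPTS (cat.), MeOH/CH2Cl2, 0 °C
Reagents that add atoms: none
Why: Mild acid-catalysed methanolysis cleaves the TES ether selectively while the hindered neopentyl TBS ether survives.

Step 17
Reactants: 26 (1R,2S,3S)-3-[(1R)-1-[(tert-butyldimethylsilyl)oxy]prop-2-en-1-yl]-2-[(1S)-1-hydroxy-3-methylbut-3-en-1-yl]-3-methyl-1-(propan-2-yl)cyclopentan-1-ol; 27 4-methoxybenzoyl chloride
Product: 28 (1S)-1-[(1S,2R,5S)-5-[(1R)-1-[(tert-butyldimethylsilyl)oxy]prop-2-en-1-yl]-2-hydroxy-5-methyl-2-(propan-2-yl)cyclopentyl]-3-methylbut-3-en-1-yl 4-methoxybenzoate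
Conditions: 27 (1.5 equiv), Et3N, DMAP (cat.), CH2Cl2, 0 °C → rt
Reagents that add atoms: none
Why: DMAP-catalysed esterification acylates the only free secondary hydroxyl, the tertiary C-4 hydroxyl being inert under these conditions.

Step 18
Reactants: 28 (1S)-1-[(1S,2R,5S)-5-[(1R)-1-[(tert-butyldimethylsilyl)oxy]prop-2-en-1-yl]-2-hydroxy-5-methyl-2-(propan-2-yl)cyclopentyl]-3-methylbut-3-en-1-yl 4-methoxybenzoate
Product: 29 (1S)-1-[(1S,2R,5S)-2-hydroxy-5-[(1R)-1-hydroxyprop-2-en-1-yl]-5-methyl-2-(propan-2-yl)cyclopentyl]-3-methylbut-3-en-1-yl 4-methoxybenzoate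
Conditions: HF·pyridine, pyridine, THF, 0 °C → rt
Reagents that add atoms: none
Why: Buffered fluoride desilylation frees the C-10 allylic alcohol without the basic conditions that could cause acyl migration.

Step 19
Reactants: 29 (1S)-1-[(1S,2R,5S)-2-hydroxy-5-[(1R)-1-hydroxyprop-2-en-1-yl]-5-methyl-2-(propan-2-yl)cyclopentyl]-3-methylbut-3-en-1-yl 4-methoxybenzoate
Product: 30 (3R,3aS,4S,8R,8aS)-3,8-dihydroxy-6,8a-dimethyl-3-(propan-2-yl)-1,2,3,3a,4,5,8,8a-octahydroazulen-4-yl 4-methoxybenzoate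
Conditions: second-generation Grubbs catalyst (5 mol %), 1,4-benzoquinone (10 mol %), CH2Cl2 (2 mM), 40 °C
Reagents that add atoms: none
Why: Ring-closing metathesis between the vinyl carbinol (helped by its free allylic hydroxyl) and the methallyl group forms the trisubstituted C-8=C-9 alkene and the trans-fused seven-membered ring, with all five stereocentres already fixed.

## Compound list

1 | ethyl 4-oxopentanoate (ethyl levulinate) | CCOC(=O)CCC(C)=O | starting material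
2 | ethyl 3-(2-methyl-1,3-dioxolan-2-yl)propanoate | CCOC(=O)CCC1(C)OCCO1 | intermediate
3 | 3-(2-methyl-1,3-dioxolan-2-yl)propanoic acid | OC(=O)CCC1(C)OCCO1 | intermediate
4 | (4S)-4-benzyl-1,3-oxazolidin-2-one | O=C1N[C@@H](Cc2ccccc2)CO1 | starting material
5 | 3-(2-methyl-1,3-dioxolan-2-yl)propanoic pivalic anhydride (not isolated) | CC(C)(C)C(=O)OC(=O)CCC1(C)OCCO1 | intermediate
6 | (4S)-4-benzyl-3-[3-(2-methyl-1,3-dioxolan-2-yl)propanoyl]-1,3-oxazolidin-2-one | O=C(CCC1(C)OCCO1)N2C(=O)OC[C@@H]2Cc3ccccc3 | intermediate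
7 | acrolein (prop-2-enal) | C=CC=O | starting material
8 | dibutylboron Z-enolate of 6 (not isolated) | CCCCB(CCCC)O/C(=C\CC1(C)OCCO1)N2C(=O)OC[C@@H]2Cc3ccccc3 | intermediate
9 | (4S)-4-benzyl-3-[(2S,3R)-3-hydroxy-2-[(2-methyl-1,3-dioxolan-2-yl)methyl]pent-4-enoyl]-1,3-oxazolidin-2-one | O=C([C@@H](CC1(C)OCCO1)[C@H](O)C=C)N2C(=O)OC[C@@H]2Cc3ccccc3 | intermediate
10 | methyl (2S,3R)-3-hydroxy-2-[(2-methyl-1,3-dioxolan-2-yl)methyl]pent-4-enoate | COC(=O)[C@@H](CC1(C)OCCO1)[C@H](O)C=C | intermediate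
11 | dilithium alkoxide-enolate (dianion) of 10 (not isolated) | [Li+].[Li+].CO/C([O-])=C(\CC1(C)OCCO1)[C@H]([O-])C=C | intermediate
12 | methyl (2S,3R)-3-hydroxy-2-methyl-2-[(2-methyl-1,3-dioxolan-2-yl)methyl]pent-4-enoate | COC(=O)[C@@](C)(CC1(C)OCCO1)[C@H](O)C=C | intermediate
13 | methyl (2S,3R)-3-[(tert-butyldimethylsilyl)oxy]-2-methyl-2-[(2-methyl-1,3-dioxolan-2-yl)methyl]pent-4-enoate | COC(=O)[C@@](C)(CC1(C)OCCO1)[C@H](O[Si](C)(C)C(C)(C)C)C=C | intermediate
14 | (2R,3R)-3-[(tert-butyldimethylsilyl)oxy]-2-methyl-2-[(2-methyl-1,3-dioxolan-2-yl)methyl]pent-4-en-1-ol | OC[C@@](C)(CC1(C)OCCO1)[C@H](O[Si](C)(C)C(C)(C)C)C=C | intermediate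
15 | (2S,3R)-3-[(tert-butyldimethylsilyl)oxy]-2-methyl-2-[(2-methyl-1,3-dioxolan-2-yl)methyl]pent-4-enal | O=C[C@@](C)(CC1(C)OCCO1)[C@H](O[Si](C)(C)C(C)(C)C)C=C | intermediate
16 | (2S,3R)-3-[(tert-butyldimethylsilyl)oxy]-2-methyl-2-(2-oxopropyl)pent-4-enal (not isolated) | O=C[C@@](C)(CC(C)=O)[C@H](O[Si](C)(C)C(C)(C)C)C=C | intermediate
17 | 4-[(1R)-1-[(tert-butyldimethylsilyl)oxy]prop-2-en-1-yl]-3-hydroxy-4-methylcyclopentan-1-one, quaternary centre as in 18, both carbinol epimers (not isolated) | O=C1CC(O)[C@](C)([C@H](O[Si](C)(C)C(C)(C)C)C=C)C1 | intermediate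
18 | (4R)-4-[(1R)-1-[(tert-butyldimethylsilyl)oxy]prop-2-en-1-yl]-4-methylcyclopent-2-en-1-one | O=C1C=C[C@](C)([C@H](O[Si](C)(C)C(C)(C)C)C=C)C1 | intermediate
19 | 3-methylbut-3-en-1-ol | C=C(C)CCO | starting material
20 | 3-methylbut-3-enal | C=C(C)CC=O | intermediate
21 | dibutyl{[(3S)-3-[(1R)-1-[(tert-butyldimethylsilyl)oxy]prop-2-en-1-yl]-3-methylcyclopenta-1,4-dien-1-yl]oxy}borane (not isolated) | CCCCB(CCCC)OC1=C[C@@](C)([C@H](O[Si](C)(C)C(C)(C)C)C=C)C=C1 | intermediate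
22 | (4S,5S)-4-[(1R)-1-[(tert-butyldimethylsilyl)oxy]prop-2-en-1-yl]-5-[(1S)-1-hydroxy-3-methylbut-3-en-1-yl]-4-methylcyclopent-2-en-1-one | C=C(C)C[C@H](O)[C@H]1C(=O)C=C[C@]1(C)[C@H](O[Si](C)(C)C(C)(C)C)C=C | intermediate
23 | (4S,5S)-4-[(1R)-1-[(tert-butyldimethylsilyl)oxy]prop-2-en-1-yl]-4-methyl-5-[(1S)-3-methyl-1-[(triethylsilyl)oxy]but-3-en-1-yl]cyclopent-2-en-1-one | C=C(C)C[C@H](O[Si](CC)(CC)CC)[C@H]1C(=O)C=C[C@]1(C)[C@H](O[Si](C)(C)C(C)(C)C)C=C | intermediate
24 | (2S,3S)-3-[(1R)-1-[(tert-butyldimethylsilyl)oxy]prop-2-en-1-yl]-3-methyl-2-[(1S)-3-methyl-1-[(triethylsilyl)oxy]but-3-en-1-yl]cyclopentan-1-one | C=C(C)C[C@H](O[Si](CC)(CC)CC)[C@H]1C(=O)CC[C@]1(C)[C@H](O[Si](C)(C)C(C)(C)C)C=C | intermediate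
25 | (1R,2S,3S)-3-[(1R)-1-[(tert-butyldimethylsilyl)oxy]prop-2-en-1-yl]-3-methyl-2-[(1S)-3-methyl-1-[(triethylsilyl)oxy]but-3-en-1-yl]-1-(propan-2-yl)cyclopentan-1-ol | C=C(C)C[C@H](O[Si](CC)(CC)CC)[C@H]1[C@](O)(C(C)C)CC[C@]1(C)[C@H](O[Si](C)(C)C(C)(C)C)C=C | intermediate
26 | (1R,2S,3S)-3-[(1R)-1-[(tert-butyldimethylsilyl)oxy]prop-2-en-1-yl]-2-[(1S)-1-hydroxy-3-methylbut-3-en-1-yl]-3-methyl-1-(propan-2-yl)cyclopentan-1-ol | C=C(C)C[C@H](O)[C@H]1[C@](O)(C(C)C)CC[C@]1(C)[C@H](O[Si](C)(C)C(C)(C)C)C=C | intermediate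
27 | 4-methoxybenzoyl chloride | COc1ccc(cc1)C(Cl)=O | starting material
28 | (1S)-1-[(1S,2R,5S)-5-[(1R)-1-[(tert-butyldimethylsilyl)oxy]prop-2-en-1-yl]-2-hydroxy-5-methyl-2-(propan-2-yl)cyclopentyl]-3-methylbut-3-en-1-yl 4-methoxybenzoate | C=C(C)C[C@H](OC(=O)c1ccc(OC)cc1)[C@H]2[C@](O)(C(C)C)CC[C@]2(C)[C@H](O[Si](C)(C)C(C)(C)C)C=C | intermediate
29 | (1S)-1-[(1S,2R,5S)-2-hydroxy-5-[(1R)-1-hydroxyprop-2-en-1-yl]-5-methyl-2-(propan-2-yl)cyclopentyl]-3-methylbut-3-en-1-yl 4-methoxybenzoate | C=C(C)C[C@H](OC(=O)c1ccc(OC)cc1)[C@H]2[C@](O)(C(C)C)CC[C@]2(C)[C@H](O)C=C | intermediate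
30 | (3R,3aS,4S,8R,8aS)-3,8-dihydroxy-6,8a-dimethyl-3-(propan-2-yl)-1,2,3,3a,4,5,8,8a-octahydroazulen-4-yl 4-methoxybenzoate | COc1ccc(C(=O)O[C@H]2CC(C)=C[C@@H](O)[C@@]3(C)CC[C@@](O)(C(C)C)[C@H]23)cc1 | target

## Totals and risks

Total step count: 19. Longest linear sequence: 18 steps (steps 1–10, then 12–19); step 11 is a one-step side branch.

Most likely to fail:

Step 12 (key aldol). The β,γ-unsaturated aldehyde 20 is prone to conjugation and self-condensation, and the enolate carbon sits next to a quaternary centre. Fallback: set out from 18, deprotonate with LiN(iPr)2 at −78 °C and trap with Me3SiCl to give {[(3S)-3-[(1R)-1-[(tert-butyldimethylsilyl)oxy]prop-2-en-1-yl]-3-methylcyclopenta-1,4-dien-1-yl]oxy}trimethylsilane F1. Then run a Mukaiyama aldol addition of F1 to 20 with TiCl4 in CH2Cl2 at −78 °C, so the aldehyde never meets a basic enolate. Aqueous work-up comes back to the route at 22; the C-5/C-6 ratio must be checked and the syn isomer removed by chromatography.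

Step 15 (isopropyl addition). The ketone is hindered and enolisable, and the isopropyl reagent can transfer hydride. Fallback: set out from 24 and close the seven-membered ring first. Ring-closing metathesis (second-generation Hoveyda–Grubbs catalyst, toluene, 80 °C) gives the bicyclic ketone (3aS,4S,8R,8aS)-8-[(tert-butyldimethylsilyl)oxy]-6,8a-dimethyl-4-[(triethylsilyl)oxy]-2,3a,4,5,8,8a-hexahydroazulen-3(1H)-one F2, whose carbonyl is now flanked only by ring atoms. The smaller sp2 nucleophile CH2=C(CH3)MgBr/CeCl3, which cannot deliver hydride, adds from the face opposite the angular methyl to give the isopropenyl carbinol (3S,3aS,4S,8R,8aS)-8-[(tert-butyldimethylsilyl)oxy]-6,8a-dimethyl-3-(prop-1-en-2-yl)-4-[(triethylsilyl)oxy]-1,2,3,3a,4,5,8,8a-octahydroazulen-3-ol F3. Hydrogenation with RhCl(PPh3)3/H2 saturates only the 1,1-disubstituted alkene and gives the isopropyl carbinol (3R,3aS,4S,8R,8aS)-8-[(tert-butyldimethylsilyl)oxy]-6,8a-dimethyl-3-(propan-2-yl)-4-[(triethylsilyl)oxy]-1,2,3,3a,4,5,8,8a-octahydroazulen-3-ol F4. Tetrabutylammonium fluoride removes both silyl groups to give the triol (3R,3aS,4S,8R,8aS)-6,8a-dimethyl-3-(propan-2-yl)-1,2,3,3a,4,5,8,8a-octahydroazulene-3,4,8-triol F5. One equivalent of 27 (Et3N, DMAP, 0 °C) should then acylate the C-6 hydroxyl in preference to the neopentyl C-10 hydroxyl; this selectivity is not guaranteed. The fallback comes back to the route at 30.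

Step 19 (ring-closing metathesis). Both alkenes are slow partners, and the free allylic alcohol can isomerise to the ethyl ketone or tie up the catalyst. Fallback: set out from 28 and reverse the last two operations, so that ring closure is done on the silyl-capped allylic ether. Metathesis (second-generation Hoveyda–Grubbs catalyst, toluene, 80–100 °C) gives (3R,3aS,4S,8R,8aS)-8-[(tert-butyldimethylsilyl)oxy]-3-hydroxy-6,8a-dimethyl-3-(propan-2-yl)-1,2,3,3a,4,5,8,8a-octahydroazulen-4-yl 4-methoxybenzoate F6, and HF·pyridine then removes the silyl group to come back to the route at 30.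

Further compounds
F1 | step 12 | {[(3S)-3-[(1R)-1-[(tert-butyldimethylsilyl)oxy]prop-2-en-1-yl]-3-methylcyclopenta-1,4-dien-1-yl]oxy}trimethylsilane | C[Si](C)(C)OC1=C[C@@](C)([C@H](O[Si](C)(C)C(C)(C)C)C=C)C=C1
F2 | step 15 | (3aS,4S,8R,8aS)-8-[(tert-butyldimethylsilyl)oxy]-6,8a-dimethyl-4-[(triethylsilyl)oxy]-2,3a,4,5,8,8a-hexahydroazulen-3(1H)-one | CC[Si](CC)(CC)O[C@H]1CC(C)=C[C@@H](O[Si](C)(C)C(C)(C)C)[C@@]2(C)CCC(=O)[C@H]12
F3 | step 15 | (3S,3aS,4S,8R,8aS)-8-[(tert-butyldimethylsilyl)oxy]-6,8a-dimethyl-3-(prop-1-en-2-yl)-4-[(triethylsilyl)oxy]-1,2,3,3a,4,5,8,8a-octahydroazulen-3-ol | CC[Si](CC)(CC)O[C@H]1CC(C)=C[C@@H](O[Si](C)(C)C(C)(C)C)[C@@]2(C)CC[C@@](O)(C(C)=C)[C@H]12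
F4 | step 15 | (3R,3aS,4S,8R,8aS)-8-[(tert-butyldimethylsilyl)oxy]-6,8a-dimethyl-3-(propan-2-yl)-4-[(triethylsilyl)oxy]-1,2,3,3a,4,5,8,8a-octahydroazulen-3-ol | CC[Si](CC)(CC)O[C@H]1CC(C)=C[C@@H](O[Si](C)(C)C(C)(C)C)[C@@]2(C)CC[C@@](O)(C(C)C)[C@H]12
F5 | step 15 | (3R,3aS,4S,8R,8aS)-6,8a-dimethyl-3-(propan-2-yl)-1,2,3,3a,4,5,8,8a-octahydroazulene-3,4,8-triol | O[C@H]1CC(C)=C[C@@H](O)[C@@]2(C)CC[C@@](O)(C(C)C)[C@H]12
F6 | step 19 | (3R,3aS,4S,8R,8aS)-8-[(tert-butyldimethylsilyl)oxy]-3-hydroxy-6,8a-dimethyl-3-(propan-2-yl)-1,2,3,3a,4,5,8,8a-octahydroazulen-4-yl 4-methoxybenzoate | COc1ccc(C(=O)O[C@H]2CC(C)=C[C@@H](O[Si](C)(C)C(C)(C)C)[C@@]3(C)CC[C@@](O)(C(C)C)[C@H]23)cc1
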